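**Retrosynthetic overview** (prostanoid numbering: C1 ester carbon, C4 and C12 acetoxy carbons, C9 ring ketone, C8 ring CH, C7 its CH2, C6 the adjacent alkene carbon)
1. The C12 acetate is installed last, from tertiary alcohol 23, by non-basic acetylation.
2. C6–C7 is disconnected to cross-conjugated dienone 15 (C7–C20, ring intact) and (E)-alkenylboronate 22 (C1–C6): rhodium-catalysed conjugate addition to the exocyclic C7=C8 enone, with C8 set by protonation in the same operation.
3. Enabling feature: C7 is β to the C9 carbonyl through C8, so it can be the CH2 terminus of an exo-methylene enone on the cyclopentenone ring; C8 lies next to fully substituted C12, whose OH/CH2 pair differentiates the two ring faces, shields C11 from competing addition, and cannot β-eliminate because that would give a cyclopentadienone.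
4. 15 comes from (R)-4-silyloxycyclopentenone 2 (anti propargylation sets C12; alkylation, Lindlar, oxidation, Mannich methylenation); 22 comes from acid chloride 16 and silylacetylene 17 (Noyori transfer hydrogenation sets C4, hydroboration sets the E alkene).
5. Rings: the cyclopentenone is the only ring; it is present in 2, and no ring is formed or opened in the route.

Key step: step 13

Remark: (R)-4-(tert-butyldimethylsilyloxy)cyclopent-2-en-1-one is taken as a commercial building block; the ring carbinol carbon keeps the configuration set in step 1, and its descriptor changes (S in 4–10, R from 11 on) only through CIP priorities.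

**Step 1**
Reactants: 1 propargyl bromide; 2 (R)-4-(tert-butyldimethylsilyloxy)cyclopent-2-en-1-one
Product: 4 (1S,4R)-4-(tert-butyldimethylsilyloxy)-1-(prop-2-yn-1-yl)cyclopent-2-en-1-ol, via allenylmagnesium bromide 3 (not isolated)
Conditions: Mg, HgCl2 (cat.), Et2O, 0 °C; then 2, Et2O, −78 °C; aqueous work-up
Reagents that add atoms: none
Why: Propargylation by Grignard 1,2-addition: allenylmagnesium bromide reacts through an SE2' transition state to give the homopropargylic (not allenic) tertiary alcohol, and it attacks the carbonyl face anti to the C4 silyloxy group, which sets the quaternary carbinol centre (1S, the future C12) with OH cis to OTBS; any minor syn adduct should be removed here by chromatography because after step 5 it would be the enantiomer of 10.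

**Step 2**
Reactants: 4 (1S,4R)-4-(tert-butyldimethylsilyloxy)-1-(prop-2-yn-1-yl)cyclopent-2-en-1-ol; 5 1-iodopentane
Product: 7 (1S,4R)-4-(tert-butyldimethylsilyloxy)-1-(oct-2-yn-1-yl)cyclopent-2-en-1-ol, via dilithium alkoxide acetylide 6 (not isolated)
Conditions: n-BuLi (2.2 equiv), THF, −78 to −20 °C; DMPU, then 5, −20 °C to rt; aqueous work-up
Reagents that add atoms: none
Why: Acetylide alkylation (SN2): double deprotonation gives the alkoxide–acetylide 6, whose acetylide carbon is far more nucleophilic than the hindered tertiary lithium alkoxide, so the primary iodide is attacked at carbon only in THF/DMPU and no stereocentre is touched.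

**Step 3**
Reactants: 7 (1S,4R)-4-(tert-butyldimethylsilyloxy)-1-(oct-2-yn-1-yl)cyclopent-2-en-1-ol
Product: 8 (1S,4R)-4-(tert-butyldimethylsilyloxy)-1-[(2Z)-oct-2-en-1-yl]cyclopent-2-en-1-ol
Conditions: H2 (1 atm), Pd/CaCO3 poisoned with Pb(OAc)2 (Lindlar catalyst), quinoline, EtOAc, rt
Reagents that add atoms: none
Why: Lindlar semi-hydrogenation adds H2 syn to the internal alkyne and stops at the alkene, which fixes the (Z)-C14=C15 geometry while the hindered ring alkene, the tertiary alcohol and the silyl ether are inert.

**Step 4**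
Reactants: 8 (1S,4R)-4-(tert-butyldimethylsilyloxy)-1-[(2Z)-oct-2-en-1-yl]cyclopent-2-en-1-ol
Product: 9 (1S,4R)-1-[(2Z)-oct-2-en-1-yl]cyclopent-2-ene-1,4-diol
Conditions: TBAF (1.2 equiv), THF, 0 °C to rt
Reagents that add atoms: none
Why: Fluoride-induced desilylation driven by the strong Si–F bond frees the secondary allylic alcohol without affecting either alkene or the tertiary carbinol centre.

**Step 5**
Reactants: 9 (1S,4R)-1-[(2Z)-oct-2-en-1-yl]cyclopent-2-ene-1,4-diol
Product: 10 (4S)-4-hydroxy-4-[(2Z)-oct-2-en-1-yl]cyclopent-2-en-1-one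
Conditions: activated MnO2 (excess), CH2Cl2, rt
Reagents that add atoms: none
Why: Allylic oxidation with MnO2 converts only the secondary allylic alcohol into the enone under neutral conditions, the tertiary alcohol cannot be oxidised and no alkoxide is formed, so retro-aldol scrambling of the carbinol centre (4S in 10) is avoided.

**Step 6**
Reactants: 10 (4S)-4-hydroxy-4-[(2Z)-oct-2-en-1-yl]cyclopent-2-en-1-one
Product: 12 (4R)-5-[(dimethylamino)methyl]-4-[(2Z)-oct-2-en-1-yl]-4-(trimethylsilyloxy)cyclopent-2-en-1-one (C5 epimers), via bis(trimethylsilyl) dienol ether 11 (not isolated)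
Conditions: TMSOTf (2.3 equiv), Et3N (3 equiv), CH2Cl2, 0 °C; then Me2N=CH2 I (Eschenmoser's salt, 1.3 equiv), 0 °C to rt; aqueous work-up
Reagents that add atoms: trimethylsilyl trifluoromethanesulfonate, C[Si](C)(C)OS(=O)(=O)C(F)(F)F; Eschenmoser's salt (N,N-dimethylmethylideneammonium iodide), C=[N+](C)C.[I-]
Why: Soft enolisation (TMSOTf/Et3N) first caps the tertiary alcohol and then gives the cross-conjugated 2-silyloxydiene 11, since C5 is the only enolisable position, and the Mannich reaction of this silyl enol ether with Eschenmoser's salt puts the aminomethyl carbon (future C7) on C5 without ever generating a free aldolate; the C5 centre forms as an epimer mixture that is erased in step 7.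

**Step 7**
Reactants: 12 (4R)-5-[(dimethylamino)methyl]-4-[(2Z)-oct-2-en-1-yl]-4-(trimethylsilyloxy)cyclopent-2-en-1-one (C5 epimers)
Product: 15 (4R)-4-hydroxy-5-methylidene-4-[(2Z)-oct-2-en-1-yl]cyclopent-2-en-1-one, via methiodide 13 (not isolated), via silyl ether dienone 14 (not isolated)
Conditions: MeI (excess), MeCN, rt; then NaHCO3 (aq)/CH2Cl2, rt; then AcOH/THF/H2O, 0 °C; used at once in step 13
Reagents that add atoms: none
Why: Exhaustive N-methylation followed by bicarbonate-induced Hofmann-type E1cB elimination of trimethylamine gives the exocyclic C7=C8 enone, the alternative loss of the C12 oxygen being blocked because it would create a cyclopentadienone, and dilute acetic acid then hydrolyses the tertiary TMS ether to give the dienone, which should be used at once.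

**Step 8**
Reactants: 16 methyl 4-chloro-4-oxobutanoate; 17 bis(trimethylsilyl)acetylene
Product: 18 methyl 4-oxo-6-(trimethylsilyl)hex-5-ynoate
Conditions: AlCl3 (1.1 equiv), CH2Cl2, 0 °C
Reagents that add atoms: none
Why: Friedel–Crafts acylation of the silylalkyne by ipso-substitution (β-silyl stabilisation of the vinyl cation) gives the silyl ynone, and it should stop after one acylation because the product alkyne is deactivated.

**Step 9**
Reactants: 18 methyl 4-oxo-6-(trimethylsilyl)hex-5-ynoate
Product: 19 methyl (4S)-4-hydroxy-6-(trimethylsilyl)hex-5-ynoate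
Conditions: Ru[(S,S)-TsDPEN](p-cymene) (preformed amido complex, 1 mol%), i-PrOH, rt
Reagents that add atoms: none
Why: Noyori asymmetric transfer hydrogenation of the ynone, in which the alkyne takes the place of the aryl group of an aryl ketone in the six-membered hydride and proton transfer, so the (S,S)-catalyst should give the (S)-propargylic alcohol (C4), and the base-free medium should keep the γ-hydroxy ester from lactonising before step 10.

**Step 10**
Reactants: 19 methyl (4S)-4-hydroxy-6-(trimethylsilyl)hex-5-ynoate
Product: 20 methyl (4S)-4-acetoxy-6-(trimethylsilyl)hex-5-ynoate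
Conditions: Ac2O, pyridine, DMAP (cat.), CH2Cl2, 0 °C
Reagents that add atoms: acetic anhydride, CC(=O)OC(C)=O
Why: DMAP-catalysed acetylation of the secondary alcohol installs the C4 acetate of the target and blocks lactonisation, with no change at the stereocentre.

**Step 11**
Reactants: 20 methyl (4S)-4-acetoxy-6-(trimethylsilyl)hex-5-ynoate
Product: 21 methyl (4S)-4-acetoxyhex-5-ynoate
Conditions: TBAF (1.1 equiv), AcOH (1.2 equiv), THF, 0 °C
Reagents that add atoms: none
Why: Fluoride protodesilylation of the alkynylsilane is fast at 0 °C and the acetic acid buffer keeps the medium non-basic, so the propargylic acetate and the methyl ester should survive.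

**Step 12**
Reactants: 21 methyl (4S)-4-acetoxyhex-5-ynoate
Product: 22 methyl (4S,5E)-4-acetoxy-6-(4,4,5,5-tetramethyl-1,3,2-dioxaborolan-2-yl)hex-5-enoate
Conditions: pinacolborane (1.5 equiv), Cy2BH (10 mol%), neat, rt
Reagents that add atoms: pinacolborane, CC1(C)OBOC1(C)C
Why: Dicyclohexylborane-catalysed hydroboration with pinacolborane adds H and B syn across the terminal alkyne with boron at the terminal carbon, which gives the (E)-alkenylboronate and fixes the C5=C6 geometry without touching C4.

**Step 13**
Reactants: 15 (4R)-4-hydroxy-5-methylidene-4-[(2Z)-oct-2-en-1-yl]cyclopent-2-en-1-one; 22 methyl (4S,5E)-4-acetoxy-6-(4,4,5,5-tetramethyl-1,3,2-dioxaborolan-2-yl)hex-5-enoate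
Product: 23 methyl (4S,5E)-4-acetoxy-7-[(1S,5R)-5-hydroxy-5-[(2Z)-oct-2-en-1-yl]-2-oxocyclopent-3-en-1-yl]hept-5-enoate
Conditions: [Rh(cod)OH]2 (3 mol%), 22 (1.4 equiv), 1,4-dioxane/H2O (10:1), 20 °C, no added base
Reagents that add atoms: none
Why: The alkenyl group is transmetalated from boron to the hydroxorhodium complex, the exocyclic C7=C8 enone inserts into the Rh–alkenyl bond with formation of the C6–C7 bond to give an oxa-π-allyl rhodium enolate, and water hydrolyses this enolate, protonating C8 and regenerating Rh–OH. The closest known reaction type is the Hayashi–Miyaura conjugate addition of alkenylboron reagents to enones, in its conjugate addition–protonation variant on α-methylene carbonyl compounds. No ring is closed. The new C8 stereocentre is set under substrate control by C12: the proton should arrive on the enolate face that carries the small C12 hydroxyl (which can also relay water by hydrogen bonding) and not on the face shielded by the C13 methylene chain, so H8 ends syn to OH and the two carbon chains end cis (8S), while C4 and the E alkene are carried over unchanged from 22 and C12 is untouched. The step needs attack at the unhindered terminal CH2 (C7) and not at ring carbon C11, which is secured by C11 being neopentylic next to quaternary C12; it needs protonation to outrun β-hydroxy elimination, which is disfavoured because it would create a cyclopentadienone; and it needs base-free ambient conditions so that the acetate, the ester, the tertiary aldol and the new epimerisable C8 centre survive.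

**Step 14**
Reactants: 23 methyl (4S,5E)-4-acetoxy-7-[(1S,5R)-5-hydroxy-5-[(2Z)-oct-2-en-1-yl]-2-oxocyclopent-3-en-1-yl]hept-5-enoate
Product: 24 methyl (4S,5E)-4-acetoxy-7-[(1S,5R)-5-acetoxy-5-[(2Z)-oct-2-en-1-yl]-2-oxocyclopent-3-en-1-yl]hept-5-enoate
Conditions: Ac2O (3 equiv), Sc(OTf)3 (2 mol%), MeCN, −20 °C
Reagents that add atoms: acetic anhydride, CC(=O)OC(C)=O
Why: Sc(OTf)3-catalysed acylation with Ac2O acetylates even hindered tertiary alcohols at low temperature under non-basic conditions, so the epimerisable C8 centre and the base-labile β-acyloxy ketone are not exposed to base, and ionisation or elimination at C12 is not available because either would lead to a cyclopentadienyl cation or a cyclopentadienone.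

**Compound list**
1 | propargyl bromide (3-bromoprop-1-yne) | C#CCBr | starting material
2 | (R)-4-(tert-butyldimethylsilyloxy)cyclopent-2-en-1-one | O=C1C=C[C@H](O[Si](C)(C)C(C)(C)C)C1 | starting material
3 | allenylmagnesium bromide | C=C=C[Mg]Br | intermediate
4 | (1S,4R)-4-(tert-butyldimethylsilyloxy)-1-(prop-2-yn-1-yl)cyclopent-2-en-1-ol | C#CC[C@@]1(O)C=C[C@H](O[Si](C)(C)C(C)(C)C)C1 | intermediate
5 | 1-iodopentane | CCCCCI | starting material
6 | dilithium alkoxide acetylide of 4 | [Li+].[Li+].[C-]#CC[C@@]1([O-])C=C[C@H](O[Si](C)(C)C(C)(C)C)C1 | intermediate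
7 | (1S,4R)-4-(tert-butyldimethylsilyloxy)-1-(oct-2-yn-1-yl)cyclopent-2-en-1-ol | CCCCCC#CC[C@@]1(O)C=C[C@H](O[Si](C)(C)C(C)(C)C)C1 | intermediate
8 | (1S,4R)-4-(tert-butyldimethylsilyloxy)-1-[(2Z)-oct-2-en-1-yl]cyclopent-2-en-1-ol | CCCCC/C=C\C[C@@]1(O)C=C[C@H](O[Si](C)(C)C(C)(C)C)C1 | intermediate
9 | (1S,4R)-1-[(2Z)-oct-2-en-1-yl]cyclopent-2-ene-1,4-diol | CCCCC/C=C\C[C@@]1(O)C=C[C@H](O)C1 | intermediate
10 | (4S)-4-hydroxy-4-[(2Z)-oct-2-en-1-yl]cyclopent-2-en-1-one | CCCCC/C=C\C[C@@]1(O)C=CC(=O)C1 | intermediate
11 | (5R)-5-[(2Z)-oct-2-en-1-yl]-2,5-bis(trimethylsilyloxy)cyclopenta-1,3-diene | CCCCC/C=C\C[C@@]1(O[Si](C)(C)C)C=CC(O[Si](C)(C)C)=C1 | intermediate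
12 | (4R)-5-[(dimethylamino)methyl]-4-[(2Z)-oct-2-en-1-yl]-4-(trimethylsilyloxy)cyclopent-2-en-1-one (C5 epimers) | CCCCC/C=C\C[C@@]1(O[Si](C)(C)C)C=CC(=O)C1CN(C)C | intermediate
13 | [(5R)-5-[(2Z)-oct-2-en-1-yl]-2-oxo-5-(trimethylsilyloxy)cyclopent-3-en-1-yl]-N,N,N-trimethylmethanaminium iodide (methiodide of 12) | CCCCC/C=C\C[C@@]1(O[Si](C)(C)C)C=CC(=O)C1C[N+](C)(C)C.[I-] | intermediate
14 | (4R)-5-methylidene-4-[(2Z)-oct-2-en-1-yl]-4-(trimethylsilyloxy)cyclopent-2-en-1-one | CCCCC/C=C\C[C@@]1(O[Si](C)(C)C)C=CC(=O)C1=C | intermediate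
15 | (4R)-4-hydroxy-5-methylidene-4-[(2Z)-oct-2-en-1-yl]cyclopent-2-en-1-one | CCCCC/C=C\C[C@@]1(O)C=CC(=O)C1=C | intermediate
16 | methyl 4-chloro-4-oxobutanoate | COC(=O)CCC(Cl)=O | starting material
17 | bis(trimethylsilyl)acetylene | C[Si](C)(C)C#C[Si](C)(C)C | starting material
18 | methyl 4-oxo-6-(trimethylsilyl)hex-5-ynoate | COC(=O)CCC(=O)C#C[Si](C)(C)C | intermediate
19 | methyl (4S)-4-hydroxy-6-(trimethylsilyl)hex-5-ynoate | C[Si](C)(C)C#C[C@H](CCC(=O)OC)O | intermediate
20 | methyl (4S)-4-acetoxy-6-(trimethylsilyl)hex-5-ynoate | C[Si](C)(C)C#C[C@H](CCC(=O)OC)OC(C)=O | intermediate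
21 | methyl (4S)-4-acetoxyhex-5-ynoate | C#C[C@H](CCC(=O)OC)OC(C)=O | intermediate
22 | methyl (4S,5E)-4-acetoxy-6-(4,4,5,5-tetramethyl-1,3,2-dioxaborolan-2-yl)hex-5-enoate | CC1(C)OB(/C=C/[C@H](CCC(=O)OC)OC(C)=O)OC1(C)C | intermediate
23 | methyl (4S,5E)-4-acetoxy-7-[(1S,5R)-5-hydroxy-5-[(2Z)-oct-2-en-1-yl]-2-oxocyclopent-3-en-1-yl]hept-5-enoate | CCCCC/C=C\C[C@@]1(O)C=CC(=O)[C@H]1C/C=C/[C@H](CCC(=O)OC)OC(C)=O | intermediate
24 | methyl (4S,5E)-4-acetoxy-7-[(1S,5R)-5-acetoxy-5-[(2Z)-oct-2-en-1-yl]-2-oxocyclopent-3-en-1-yl]hept-5-enoate (CNP0171642.2) | CCCCC/C=C\C[C@@]1(OC(C)=O)C=CC(=O)[C@H]1C/C=C/[C@H](CCC(=O)OC)OC(C)=O | target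

**Step count**
Total steps: 14. Longest linear sequence: 9 steps (steps 1–7, 13 and 14, from 2); the side-chain branch (steps 8–12) joins at step 13.

**Steps most likely to fail**

Step 13. The protonation of the rhodium enolate at C8 may show poor facial selectivity; lesser risks are competing addition at C11 and loss of the C12 oxygen by β-elimination. The fallback separates bond formation from the stereo-determining protonation. The coupling is run from 15 and 22 as described, and the mixture of 23 and its C8 epimer methyl (4S,5E)-4-acetoxy-7-[(1R,5R)-5-hydroxy-5-[(2Z)-oct-2-en-1-yl]-2-oxocyclopent-3-en-1-yl]hept-5-enoate F1 is converged with TMSOTf/Et3N (CH2Cl2, 0 °C) into the single bis(trimethylsilyl) dienol ether F2, in which the C8 centre is erased. F2 is then protonated at −78 °C in toluene with the Lewis acid-assisted chiral Brønsted acid made from BINOL and SnCl4 (reagent-controlled protonation of a silyl enol ether, using the BINOL enantiomer whose sense of induction matches the required 8S centre) to give the tertiary TMS ether F3. Treatment with AcOH/THF/H2O returns the route at 23.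

Step 7. The cross-conjugated dienone may oligomerise (hetero-Diels–Alder dimerisation, re-addition of liberated amine) during the Hofmann elimination and concentration, and quaternisation may be incomplete. The fallback uses an oxygen leaving group and no amine salts. It sets out from 10: dienol ether 11 is generated as in step 6 and hydroxymethylated with aqueous formaldehyde under Yb(OTf)3 catalysis (aqueous Mukaiyama aldol, THF, rt) to give (4R)-5-(hydroxymethyl)-4-[(2Z)-oct-2-en-1-yl]-4-(trimethylsilyloxy)cyclopent-2-en-1-one F4. MsCl/Et3N (CH2Cl2, 0 °C) gives the primary mesylate F5, and DBU at 0 °C eliminates it to 14, where the route is rejoined (AcOH/THF/H2O then gives 15 as in step 7).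

Step 14. Acylation of the hindered tertiary aldol may be slow, and prolonged exposure to the Lewis acid may epimerise C8 or transpose the allylic C4 acetate. The fallback moves the acetylation ahead of the coupling. It sets out from 15, which is acetylated (Ac2O, Sc(OTf)3, MeCN, −20 °C; no nucleophilic amine, which would add to the exo-methylene) to (1R)-5-methylidene-1-[(2Z)-oct-2-en-1-yl]-4-oxocyclopent-2-en-1-yl acetate F6. F6 is then coupled with 22 under the step 13 conditions, where hydrolysis of the rhodium enolate in the aqueous medium must outrun loss of acetate (again disfavoured by the cyclopentadienone it would produce). This gives 24 directly, where the route is rejoined.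

**Further compounds**
F1 | step 13 | methyl (4S,5E)-4-acetoxy-7-[(1R,5R)-5-hydroxy-5-[(2Z)-oct-2-en-1-yl]-2-oxocyclopent-3-en-1-yl]hept-5-enoate | CCCCC/C=C\C[C@@]1(O)C=CC(=O)[C@@H]1C/C=C/[C@H](CCC(=O)OC)OC(C)=O
F2 | step 13 | methyl (4S,5E)-4-acetoxy-7-[(5R)-5-[(2Z)-oct-2-en-1-yl]-2,5-bis(trimethylsilyloxy)cyclopenta-1,3-dien-1-yl]hept-5-enoate | CCCCC/C=C\C[C@@]1(O[Si](C)(C)C)C=CC(O[Si](C)(C)C)=C1C/C=C/[C@H](CCC(=O)OC)OC(C)=O
F3 | step 13 | methyl (4S,5E)-4-acetoxy-7-[(1S,5R)-5-[(2Z)-oct-2-en-1-yl]-2-oxo-5-(trimethylsilyloxy)cyclopent-3-en-1-yl]hept-5-enoate | CCCCC/C=C\C[C@@]1(O[Si](C)(C)C)C=CC(=O)[C@H]1C/C=C/[C@H](CCC(=O)OC)OC(C)=O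
F4 | step 7 | (4R)-5-(hydroxymethyl)-4-[(2Z)-oct-2-en-1-yl]-4-(trimethylsilyloxy)cyclopent-2-en-1-one (C5 epimers) | CCCCC/C=C\C[C@@]1(O[Si](C)(C)C)C=CC(=O)C1CO
F5 | step 7 | [(5R)-5-[(2Z)-oct-2-en-1-yl]-2-oxo-5-(trimethylsilyloxy)cyclopent-3-en-1-yl]methyl methanesulfonate (C1 epimers) | CCCCC/C=C\C[C@@]1(O[Si](C)(C)C)C=CC(=O)C1COS(C)(=O)=O
F6 | step 14 | (1R)-5-methylidene-1-[(2Z)-oct-2-en-1-yl]-4-oxocyclopent-2-en-1-yl acetate | CCCCC/C=C\C[C@@]1(OC(C)=O)C=CC(=O)C1=C
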